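## The problem

Target 35 is a germacranolide (numbering: C1 furanone ketone, C2=C3 furanone alkene, C4 bearing C15, C6 lactone O–CH, C7 ring fusion, C8 ester carbinol, C9 methylene, C10 methyl-bearing C–O, C11–C13 lactone acyl part). Its ten-membered carbocycle is bridged by the ring oxygen of a 3(2H)-furanone (O joins C3 and C10), so the ring to be closed is in effect a strained nine-membered oxacycle holding a trisubstituted Z C4=C5 alkene. A trans-fused α-methylene γ-lactone sits on C6/C7, a crotonate on C8 and a free allylic alcohol on C15.

Of the four stereocentres, C6, C7 and C8 are contiguous and C10 is a quaternary carbinol insulated by the C9 methylene. C6 can dictate C7 when both lie in a five-membered ring, and C10 has to be bought. C8 is the soft spot: the two carbon arms on C10 (methyl and C1) are too alike for dependable 1,3-induction, and C7 is a ring carbon without a chelating substituent.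

The α-methylene lactone (Michael acceptor), the crotonate (base- and metathesis-active), the cross-conjugated dienone and any C8 carbonyl (β-acyloxy towards both C6–O and C10–O, so prone to elimination) must appear late or stay masked. A free C8 alkoxide can also translactonise onto C12.

What opens the molecule up is the position of C8: an oxygen-bearing carbon between the C9 methylene of a tertiary carbinol and C7, the β-carbon of the lactone acyl chain. C8 can therefore enter as a doubly nucleophilic formyl equivalent, a silyl dithiane, that first opens a C10 epoxide at C9 and then, once the C10 alkoxide has taken over its silyl group, adds to C7 of a C6-substituted butenolide.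

## Retrosynthesis

**35 ⇒ 34 ⇒ 32 + 33 (C15–O benzyl bond, C8–O acyl bond).** The free allylic alcohol is masked as PMB ether 34, and the crotonate is cut back to alcohol 32 and crotonic anhydride 33. The ester goes first because a crotonate on C8 would close a seven-membered unsaturated lactone with a C6 vinyl group under metathesis and would not survive amide bases. The forward steps only ask for acylation of one hindered secondary alcohol and a buffered DDQ cleavage.

**32 ⇒ 28 (C11=C13).** Removing the exocyclic methylene removes the strongest Michael acceptor. Forward, the lactone of 28 must be enolised selectively in the presence of a free C8 hydroxyl (dianion) and aminomethylated.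

**28 ⇒ 27 (C4=C5).** The ring is cut at the alkene. Against closure at C2–C3 (ketone enolate onto an acyl group) or C1–C2 (acetylide chemistry inside the ring), an alkene metathesis needs no enolate or metal acetylide next to the lactone. Only the Z alkene fits into the oxa-bridged ring. Ring-closing metathesis onto an alkenyl 3(2H)-furanone to give this type of bicycle is known. Precursor 27 is an open triene carrying all four stereocentres.

**27 ⇒ 26 ⇒ 25 (C8–H, then C8=O from the dithiane).** The carbinol comes from ketone 26 by catalyst-controlled reduction and the ketone from dithiane 25. Keeping C8 as the dithiane until this point lets the linchpin protect C8 through seven steps at no cost.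

**25 ⇒ 24 ⇒ 23 (C5=CH2).** The metathesis handle at C6 is traced to aldehyde 24 and primary alcohol 23, that is, to the oxygenated carbon the butenolide brings along.

**23 ⇒ 21 ⇒ 20 ⇒ 15 + 18 (O–C3, then C1–C2).** The furanone is opened at its enol ether bond to an α′-oxygenated ynone (21, free diol 22), and the ynone is cut to aldehyde 15 and enyne 18. Compared with building the furanone from a C1 methyl ketone and an acyl donor, this avoids a ketone enolate beside the lactone. It also delivers C2, C3, C4, C15 and the second metathesis alkene in one piece. The fluoride that frees the C10 oxygen frees the C5 oxygen as well.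

**15 ⇒ 14 ⇒ 13.** Oxidation-level adjustment at C1 (PMB ether to alcohol to aldehyde). C10 is quaternary, so the aldehyde cannot epimerise.

**13 ⇒ 8 + 3 + 5 (C8–C9 and C7–C8).** Both bonds to C8 are cut at once. Silyl dithiane 8, epoxide 3 and butenolide 5 are one step each from 1,3-dithiane 6, (S)-2-methylglycidol 1 and (R)-5-(hydroxymethyl)furanone 4. The forward reaction must open the epoxide at CH2, move silicon from C8 to the C10 oxygen only afterwards, and add 1,4 to the butenolide anti to its C6 substituent.

**18 ⇒ 17 ⇒ 16.** The enyne comes from 2,3-dibromopropene 16 by etherification and ethynylation.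

## Roads not taken

**Alternative 1:** cut at C1–C2. Seco thioester–alkyne A1 would be cyclised with PdCl2(dppf) (divalent palladium), tri(2-furyl)phosphine, CuI (monovalent copper) and Et3N to the ten-membered Z-enynone A2; desilylation and 5-endo closure of the C10 oxygen onto C3 would then give the furanone.
- Merits: the ring closes with the methylene lactone and the crotonate already in place, so only two operations follow. The ynone-to-furanone closure is the same reaction as step 11 here.
- Weak points: the thioester sits on a fully substituted, silyloxy-bearing carbon. A copper acetylide and an amine are used beside an α-methylene lactone. Alkyne homocoupling competes at high dilution. The cyclodecenyne is strained. A1 itself still needs a stereocontrolled assembly of C6–C10.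
- Comparison: this road is better in end-game length and avoids late enolate chemistry. The chosen plan sets against it a one-flask assembly of C7–C10 from three one-step fragments and a ring closure on a substrate without electrophilic alkenes.

**Alternative 2:** cut at C5–C6. Iodo aldehyde A3 would be treated with CrCl2 (divalent chromium) and catalytic NiCl2 (divalent nickel) to give the macrocyclic carbinol A4, which then lactonises onto its C12 ester.
- Merits: this is probably the most dependable carbon–carbon closure for a ring of this size. The Z geometry is fixed in the iodide and does not rely on ring strain.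
- Weak points: C6 is created during ring closure and must come out with the configuration needed for the trans lactone, controlled only by the forming ring. The aldehyde is α to C7 and can epimerise. Lactonisation, methylenation and a large excess of chromium remain.
- Comparison: the ring closure is the more reliable one. The chosen plan instead buys C6 and derives C7 from it on a five-membered ring, where trans addition is dependable.

**Alternative 3:** cut at C2–C3 and C4–C5 through a photochemical two-carbon ring expansion. Cyclooctenone ynol ether A5 would be irradiated (350–366 nm) to the alkoxycyclobutene A6, whose thermal conrotatory opening cleaves C2–C5 and should give the 15-O-silyl ether A7.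
- Merits: furanone and ten-membered ring arise in one operation from an easier eight-membered ring. The cis ring fusion translates into the Z alkene. Only a desilylation follows.
- Weak points: a tertiary ynol ether is thermally and hydrolytically fragile. Cyclooctenones isomerise to the trans enone on irradiation. The crotonate, the methylene lactone and the product dienone are all photoactive. A5 needs its own stereocontrolled synthesis.
- Comparison: the shortest end-game of all. The chosen plan accepts more steps in exchange for ground-state reactions whose outcome can be checked one at a time.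

Key step: step 4

Remark: (S)-2-methylglycidol and (R)-5-(hydroxymethyl)furan-2(5H)-one are taken as purchasable single enantiomers.

## Route

Step 1
Reactants: 1 (S)-2-methylglycidol
Product: 3 (R)-2-[(4-methoxybenzyloxy)methyl]-2-methyloxirane, via sodium alkoxide 2 (not isolated)
Conditions: NaH, PMBCl, Bu4NI (cat.), THF/DMF, 0 °C → rt
Reagents that add atoms: 4-methoxybenzyl chloride, COc1ccc(CCl)cc1
Why: Williamson etherification of the primary alkoxide; epoxide migration would need substitution at the fully substituted carbon, so the C10 configuration of 1 is carried into 3 (the descriptor changes only because the ranking of the two CH2 arms changes).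

Step 2
Reactants: 4 (R)-5-(hydroxymethyl)furan-2(5H)-one
Product: 5 (R)-5-[(tert-butyldiphenylsilyloxy)methyl]furan-2(5H)-one
Conditions: TBDPSCl, imidazole, CH2Cl2, 0 °C → rt
Reagents that add atoms: tert-butyl(chloro)diphenylsilane, CC(C)(C)[Si](Cl)(c1ccccc1)c1ccccc1
Why: Standard silylation of a primary alcohol; the bulky silyloxymethyl group later shields one face of the butenolide.

Step 3
Reactants: 6 1,3-dithiane
Product: 8 2-(tert-butyldimethylsilyl)-1,3-dithiane, via 2-lithio-1,3-dithiane 7 (not isolated)
Conditions: n-BuLi, THF, −30 °C; TBSCl, −78 °C → rt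
Reagents that add atoms: tert-butyl(chloro)dimethylsilane, CC(C)(C)[Si](C)(C)Cl
Why: Deprotonation of the dithiane and C-silylation give the linchpin.

Step 4
Reactants: 8 2-(tert-butyldimethylsilyl)-1,3-dithiane; 3 epoxide PMB ether; 5 silyl butenolide
Product: 13 dithiane-linked trans-lactone, via lithiated silyl dithiane 9 (not isolated), via lithium alkoxide 10 (not isolated), via Brook-rearranged lithiodithiane 11 (not isolated), via lithium lactone enolate 12 (not isolated)
Conditions: t-BuLi, Et2O, −78 → −45 °C; 3, −78 → −25 °C; 5, THF/HMPA, −78 °C; aq NH4Cl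
Reagents that add atoms: none
Why: t-BuLi removes the C2 proton of 8, and in ether the contact ion pair 9 opens epoxide 3 by SN2 at its unsubstituted CH2 (C9), leaving the quaternary C10 untouched and giving alkoxide 10, which keeps its C–Si bond in this solvent. Adding HMPA/THF with the butenolide triggers the 1,4-Brook shift of silicon from C8 to the C10 oxygen through a five-membered silicate; this protects the tertiary oxygen and regenerates a carbanion at C8 (11) without a second base. As a solvent-separated ion pair, 11 adds 1,4 to butenolide 5 to form C7–C8, and enolate 12 is protonated on work-up. The closest known reaction types are the dithiane anion relay (epoxide opening, then solvent-controlled Brook rearrangement) and the conjugate addition of 2-lithiodithianes to butenolides in HMPA; the step joins the two. No ring is closed. The one new stereocentre, C7, is controlled by the C6 silyloxymethyl group of 5: the nucleophile enters anti to it and gives the trans lactone, while C6 and C10 are purchased. The step needs attack at CH2 instead of the quaternary carbon (sterics), Brook migration only after the epoxide is consumed (solvent switch), and 1,4- over 1,2-addition or γ-deprotonation (HMPA, −78 °C, soft hindered anion).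

Step 5
Reactants: 13 dithiane-linked trans-lactone
Product: 14 C1 primary alcohol
Conditions: DDQ, CH2Cl2/pH 7 buffer, 0 °C
Reagents that add atoms: none
Why: Oxidative PMB cleavage; silyl ethers and lactone are inert, and a short buffered exposure at 0 °C should leave the dithiane untouched.

Step 6
Reactants: 14 C1 primary alcohol
Product: 15 C1 aldehyde
Conditions: (COCl)2, DMSO, CH2Cl2, −78 °C; Et3N, −78 → 0 °C
Reagents that add atoms: none
Why: Swern oxidation tolerates the dithiane; the aldehyde sits on quaternary C10 and cannot epimerise.

Step 7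
Reactants: 16 2,3-dibromopropene
Product: 17 2-bromoallyl 4-methoxybenzyl ether
Conditions: 4-methoxybenzyl alcohol, NaH, THF, 0 °C; 16, Bu4NI (cat.), rt
Reagents that add atoms: 4-methoxybenzyl alcohol, COc1ccc(CO)cc1
Why: Williamson etherification at the allylic bromide; the vinylic bromide does not react.

Step 8
Reactants: 17 2-bromoallyl 4-methoxybenzyl ether
Product: 18 2-[(4-methoxybenzyloxy)methyl]but-1-en-3-yne
Conditions: HC≡CMgBr, ZnBr2, THF, 0 °C; 17, Pd(PPh3)4 (zerovalent palladium, 5 mol %), 50 °C
Reagents that add atoms: ethynylmagnesium bromide, C#C[Mg]Br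
Why: Negishi coupling of an alkenyl bromide with ethynylzinc bromide gives the terminal enyne directly, without a silyl protection and deprotection.

Step 9
Reactants: 18 enyne; 15 C1 aldehyde
Product: 20 C1 propargylic alcohol (both C1 epimers), via lithium acetylide 19 (not isolated)
Conditions: 18, n-BuLi, THF, −78 °C; 15, −78 °C; aq NH4Cl
Reagents that add atoms: none
Why: 1,2-Addition of a lithium acetylide to the aldehyde, which is far more electrophilic than the lactone at −78 °C; this forms C1–C2, and the C1 carbinol configuration is irrelevant because it is oxidised next.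

Step 10
Reactants: 20 C1 propargylic alcohol
Product: 21 α′-silyloxy enynone
Conditions: MnO2 (activated, excess), CH2Cl2, rt
Reagents that add atoms: none
Why: Neutral oxidation of a propargylic alcohol to the ynone; dithiane sulfur and the PMB ether are not affected.

Step 11
Reactants: 21 α′-silyloxy enynone
Product: 23 furanone primary alcohol, via hydroxy ynone 22 (not isolated)
Conditions: Bu4NF, THF, 0 °C → rt
Reagents that add atoms: none
Why: Fluoride removes both silyl groups; the freed C10 oxygen adds 5-endo-dig to the ynone β-carbon C3 and protonation at C2 gives the 3(2H)-furanone, a known closure of α′-hydroxy ynones. No bond to C10 is broken, and the C5 hydroxyl is released in the same flask.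

Step 12
Reactants: 23 furanone primary alcohol
Product: 24 C5 aldehyde
Conditions: SO3·pyridine, DMSO, iPr2NEt, CH2Cl2, 0 °C
Reagents that add atoms: none
Why: Parikh–Doering oxidation is compatible with the dithiane; the α-oxygenated aldehyde is used crude, and the trans lactone is the thermodynamically favoured C6 epimer.

Step 13
Reactants: 24 C5 aldehyde
Product: 25 C6-vinyl dithiane triene
Conditions: Ph3PCH3Br, KN(SiMe3)2, THF, 0 °C; 24, −78 → 0 °C
Reagents that add atoms: methyltriphenylphosphonium bromide, C[P+](c1ccccc1)(c1ccccc1)c1ccccc1.[Br-]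
Why: Wittig methylenation; the aldehyde is by far the most electrophilic carbonyl, the furanone being a vinylogous ester and the lactone an ester.

Step 14
Reactants: 25 C6-vinyl dithiane triene
Product: 26 C8 ketone
Conditions: MeI, CaCO3, MeCN/H2O (9:1), 40 °C
Reagents that add atoms: water, O
Why: S-Methylation and hydrolysis unmask the ketone under near-neutral conditions, chosen because 26 is β-acyloxy on both sides and would eliminate, or epimerise at C7, under stronger base.

Step 15
Reactants: 26 C8 ketone
Product: 27 (8R)-carbinol
Conditions: (S)-2-methyl-CBS-oxazaborolidine, catecholborane, toluene, −78 °C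
Reagents that add atoms: none
Why: Corey–Bakshi–Shibata reduction; the ketone should bind anti to its α-branched C7 arm and take hydride on the face that gives 8R. Catalyst control is used because neither C7 nor the etherified C10 oxygen offers a dependable directing effect. Catecholborane at −78 °C should not touch the vinylogous ester, lactone or alkenes.

Step 16
Reactants: 27 (8R)-carbinol
Product: 28 bicyclic alcohol
Conditions: Hoveyda–Grubbs second-generation catalyst [(H2IMes)Cl2Ru(=CH-C6H4-2-OiPr)] (15 mol %), toluene (1 mM), 80 °C
Reagents that add atoms: none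
Why: Ring-closing metathesis: the ruthenium carbene loads at the monosubstituted C6 vinyl group and closes onto the 1,1-disubstituted C4 methylene with loss of ethylene. Closure of alkenyl 3(2H)-furanones to this oxa-bridged bicycle is a known use of the reaction, and only the Z alkene fits into the nine-membered oxacycle.

Step 17
Reactants: 28 bicyclic alcohol
Product: 32 α-methylene lactone alcohol, via dilithio alkoxide enolate 29 (not isolated), via Mannich base 30 (not isolated), via ammonium iodide 31 (not isolated)
Conditions: LiN(iPr)2 (2.5 equiv), THF, −78 °C; CH2=NMe2+ I−, −78 → 0 °C; MeI, MeOH, rt; aq NaHCO3, CH2Cl2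
Reagents that add atoms: Eschenmoser's salt (N,N-dimethylmethyleneiminium iodide), C=[N+](C)C.[I-]
Why: Kinetic lactone enolate (after the alkoxide), Mannich reaction, quaternisation and E1cB elimination give the exocyclic methylene. Once the lactone is an enolate it cannot be attacked by the C8 alkoxide, and the transient C11 centre is erased on elimination.

Step 18
Reactants: 32 α-methylene lactone alcohol; 33 crotonic anhydride
Product: 34 15-O-PMB ether of the target
Conditions: DMAP, Et3N, CH2Cl2, 0 °C → rt
Reagents that add atoms: none
Why: DMAP-catalysed acylation of the only hydroxyl; the crotonate is introduced after the metathesis and enolate steps it would not survive.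

Step 19
Reactants: 34 15-O-PMB ether of the target
Product: 35 CNP0225232.1
Conditions: DDQ, CH2Cl2/pH 7 buffer, 0 °C
Reagents that add atoms: none
Why: Oxidative cleavage of the allylic PMB ether; methylene lactone, crotonate and dienone are inert to DDQ under these conditions.

## Compound list

1 | (S)-2-methylglycidol | OC[C@@]1(C)CO1 | starting material
2 | sodium alkoxide of 1 | [Na]OC[C@@]1(C)CO1 | intermediate
3 | (R)-2-[(4-methoxybenzyloxy)methyl]-2-methyloxirane (PMB ether of 1; oxirane C = C10, ring CH2 = C9) | COc1ccc(COC[C@@]2(C)CO2)cc1 | intermediate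
4 | (R)-5-(hydroxymethyl)furan-2(5H)-one | O=C1O[C@@H](CO)C=C1 | starting material
5 | (R)-5-[(tert-butyldiphenylsilyloxy)methyl]furan-2(5H)-one | O=C1O[C@@H](CO[Si](c2ccccc2)(c2ccccc2)C(C)(C)C)C=C1 | intermediate
6 | 1,3-dithiane | C1CSCSC1 | starting material
7 | 2-lithio-1,3-dithiane | [Li]C1SCCCS1 | intermediate
8 | 2-(tert-butyldimethylsilyl)-1,3-dithiane | C[Si](C)(C(C)(C)C)C1SCCCS1 | intermediate
9 | 2-lithio-2-(tert-butyldimethylsilyl)-1,3-dithiane | [Li]C1([Si](C)(C)C(C)(C)C)SCCCS1 | intermediate
10 | lithium alkoxide from epoxide opening (C10–OLi, silicon still on C8; C10 as in 3) | [Li]O[C@@](C)(COCc1ccc(OC)cc1)CC1([Si](C)(C)C(C)(C)C)SCCCS1 | intermediate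
11 | 2-lithio-2-[(2R)-2-(tert-butyldimethylsilyloxy)-3-(4-methoxybenzyloxy)-2-methylpropyl]-1,3-dithiane (C8 carbanion after the Brook shift) | [Li]C1(C[C@@](C)(O[Si](C)(C)C(C)(C)C)COCc2ccc(OC)cc2)SCCCS1 | intermediate
12 | lithium enolate of lactone 13 | [Li]OC1=C[C@@H](C2(SCCCS2)C[C@@](C)(O[Si](C)(C)C(C)(C)C)COCc2ccc(OC)cc2)[C@H](CO[Si](c2ccccc2)(c2ccccc2)C(C)(C)C)O1 | intermediate
13 | (4R,5R)-5-[(tert-butyldiphenylsilyloxy)methyl]-4-{2-[(2R)-2-(tert-butyldimethylsilyloxy)-3-(4-methoxybenzyloxy)-2-methylpropyl]-1,3-dithian-2-yl}dihydrofuran-2(3H)-one | O=C1O[C@@H](CO[Si](c2ccccc2)(c2ccccc2)C(C)(C)C)[C@@H](C1)C1(SCCCS1)C[C@@](C)(O[Si](C)(C)C(C)(C)C)COCc1ccc(OC)cc1 | intermediate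
14 | C1 primary alcohol (13 without the PMB group; C6, C7, C10 as in 13) | O=C1O[C@@H](CO[Si](c2ccccc2)(c2ccccc2)C(C)(C)C)[C@@H](C1)C1(SCCCS1)C[C@@](C)(O[Si](C)(C)C(C)(C)C)CO | intermediate
15 | C1 aldehyde (α-silyloxy aldehyde on quaternary C10) | O=C1O[C@@H](CO[Si](c2ccccc2)(c2ccccc2)C(C)(C)C)[C@@H](C1)C1(SCCCS1)C[C@@](C)(O[Si](C)(C)C(C)(C)C)C=O | intermediate
16 | 2,3-dibromopropene | C=C(Br)CBr | starting material
17 | 2-bromoallyl 4-methoxybenzyl ether | C=C(Br)COCc1ccc(OC)cc1 | intermediate
18 | 2-[(4-methoxybenzyloxy)methyl]but-1-en-3-yne | C#CC(=C)COCc1ccc(OC)cc1 | intermediate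
19 | lithium acetylide of 18 | [Li]C#CC(=C)COCc1ccc(OC)cc1 | intermediate
20 | C1 propargylic alcohol (C1–C2 joined; both C1 epimers) | O=C1O[C@@H](CO[Si](c2ccccc2)(c2ccccc2)C(C)(C)C)[C@@H](C1)C1(SCCCS1)C[C@@](C)(O[Si](C)(C)C(C)(C)C)C(O)C#CC(=C)COCc1ccc(OC)cc1 | intermediate
21 | α′-silyloxy enynone (C1 ketone, C2≡C3, C4=CH2 bearing C15H2OPMB) | O=C1O[C@@H](CO[Si](c2ccccc2)(c2ccccc2)C(C)(C)C)[C@@H](C1)C1(SCCCS1)C[C@@](C)(O[Si](C)(C)C(C)(C)C)C(=O)C#CC(=C)COCc1ccc(OC)cc1 | intermediate
22 | hydroxy ynone (C5–OH and C10–OH free) | O=C1O[C@@H](CO)[C@@H](C1)C1(SCCCS1)C[C@@](C)(O)C(=O)C#CC(=C)COCc1ccc(OC)cc1 | intermediate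
23 | furanone primary alcohol (3(2H)-furanone closed, C5–OH free, C8 dithiane) | O=C1O[C@@H](CO)[C@@H](C1)C1(SCCCS1)C[C@@]1(C)OC(C(=C)COCc2ccc(OC)cc2)=CC1=O | intermediate
24 | C5 aldehyde | O=C1O[C@@H](C=O)[C@@H](C1)C1(SCCCS1)C[C@@]1(C)OC(C(=C)COCc2ccc(OC)cc2)=CC1=O | intermediate
25 | C6-vinyl dithiane triene | O=C1O[C@@H](C=C)[C@@H](C1)C1(SCCCS1)C[C@@]1(C)OC(C(=C)COCc2ccc(OC)cc2)=CC1=O | intermediate
26 | C8 ketone | O=C1O[C@@H](C=C)[C@@H](C1)C(=O)C[C@@]1(C)OC(C(=C)COCc2ccc(OC)cc2)=CC1=O | intermediate
27 | (8R)-carbinol (open triene with C6, C7, C8, C10 in place) | O=C1O[C@@H](C=C)[C@@H](C1)[C@H](O)C[C@@]1(C)OC(C(=C)COCc2ccc(OC)cc2)=CC1=O | intermediate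
28 | bicyclic alcohol (ten-membered ring closed, Z C4=C5, C8–OH, C15–OPMB, lactone CH2) | C1C(=O)O[C@H]2/C=C(/COCc4ccc(OC)cc4)C3=CC(=O)[C@@](C)(C[C@@H](O)[C@H]12)O3 | intermediate
29 | dilithio C8 alkoxide / lactone enolate of 28 | C1=C(O[Li])O[C@H]2/C=C(/COCc4ccc(OC)cc4)C3=CC(=O)[C@@](C)(C[C@@H](O[Li])[C@H]12)O3 | intermediate
30 | Mannich base (C11–CH2NMe2; C11 not controlled) | CN(C)CC1C(=O)O[C@H]2/C=C(/COCc4ccc(OC)cc4)C3=CC(=O)[C@@](C)(C[C@@H](O)[C@H]12)O3 | intermediate
31 | trimethylammonium iodide of 30 | C[N+](C)(C)CC1C(=O)O[C@H]2/C=C(/COCc4ccc(OC)cc4)C3=CC(=O)[C@@](C)(C[C@@H](O)[C@H]12)O3.[I-] | intermediate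
32 | α-methylene lactone alcohol (C8–OH, C15–OPMB) | C=C1C(=O)O[C@H]2/C=C(/COCc4ccc(OC)cc4)C3=CC(=O)[C@@](C)(C[C@@H](O)[C@H]12)O3 | intermediate
33 | crotonic anhydride | C/C=C/C(=O)OC(=O)/C=C/C | starting material
34 | 15-O-(4-methoxybenzyl) ether of the target | C=C1C(=O)O[C@H]2/C=C(/COCc4ccc(OC)cc4)C3=CC(=O)[C@@](C)(C[C@@H](OC(=O)/C=C/C)[C@H]12)O3 | intermediate
35 | CNP0225232.1, (4Z,6S,7S,8R,10R)-8-crotonyloxy-15-hydroxy furanone germacranolide | C=C1C(=O)O[C@H]2/C=C(/CO)C3=CC(=O)[C@@](C)(C[C@@H](OC(=O)/C=C/C)[C@H]12)O3 | target

## Step count and least certain steps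

Total step count: 19. Longest linear sequence: 15 steps (1, 4, 5, 6, 9–19) from (S)-2-methylglycidol.

**Step 4 (key step).** Most likely failures: slow opening of the 2,2-disubstituted epoxide by the hindered silyl dithiane anion in ether, so that silyl migration and proton transfer start before C8–C9 is complete; or γ-deprotonation of the butenolide instead of 1,4-addition.
Fallback: the relay is given up for a two-pot sequence. It sets out from 6 and 3. 2-Lithio-1,3-dithiane 7 opens 3 in THF to the tertiary hydroxy dithiane F1. TBSOTf/2,6-lutidine gives the silyl ether F2. t-BuLi in THF/HMPA at −78 °C deprotonates F2 to the same anion 11, which is trapped with 5 and returns to the route at 13.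

**Step 15.** Most likely failure: poor facial selectivity, because the inherent bias of the ketone (a polar Felkin–Anh reading favours the 8S alcohol) may oppose the catalyst, and the C9 arm, though a methylene, is neopentyl-like.
Fallback: the substrate bias is reinforced instead of opposed, and C8 is corrected by substitution. It sets out from 26. LiBH(sec-Bu)3 or the (R)-oxazaborolidine gives the 8S alcohol F3. Mitsunobu reaction with chloroacetic acid (PPh3, DIAD) inverts C8 to the 8R chloroacetate F4. Thiourea/NaHCO3 in EtOH removes the chloroacetyl group and returns to the route at 27.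

**Step 16.** Most likely failures: oligomerisation by intermolecular metathesis at the C6 vinyl group, because closure of the strained oxa-bridged ring onto a hindered, electron-poor 1,1-disubstituted alkene is slow; and double-bond migration by catalyst decomposition products.
Fallback: the order of ring closure and C8 adjustment is changed. It sets out from 25, where the fully substituted dithiane carbon biases the chain towards the folded conformer and no hydroxyl is free. Metathesis gives the bicyclic dithiane F5. MeI/CaCO3 gives the bicyclic ketone F6. Reduction as in step 15, now on a rigid ring, returns to the route at 28.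

**Step 17.** Most likely failures: competing deprotonation at C6 (in 28 this C–H is allylic and vinylogously activated by the furanone); conjugate addition of the amide base to the dienone; translactonisation by the C8 alkoxide before the enolate has formed.
Fallback: the enolate chemistry is moved ahead of ring closure. It sets out from 27, where C6–H is only allylic to an isolated vinyl group. The same sequence leads through the dilithio species F7, the Mannich base F8 and the ammonium iodide F9 to the α-methylene triene F10. Metathesis of F10 (its acrylate-type alkene cannot ring-close with the C6 vinyl group) returns to the route at 32.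

**Step 11.** Most likely failures: incomplete cleavage of the tertiary silyl ether, or base-induced oligomerisation (oxa-Michael addition of the primary alkoxide) before cyclisation.
Fallback: base-triggered cascade is replaced by π-acid catalysis. It sets out from 21. HF·pyridine in THF/pyridine removes the silyl groups without base and hydroxy ynone 22 is isolated. AuCl3 (trivalent gold, 5 mol %) in CH2Cl2 then closes it to 23, where the route is rejoined.

## Further compounds

F1 | step 4 | (R)-1-(1,3-dithian-2-yl)-3-(4-methoxybenzyloxy)-2-methylpropan-2-ol | O[C@@](C)(COCc1ccc(OC)cc1)CC1SCCCS1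
F2 | step 4 | tert-butyldimethylsilyl ether of F1 | CC(C)(C)[Si](C)(C)O[C@@](C)(COCc1ccc(OC)cc1)CC1SCCCS1
F3 | step 15 | (8S)-carbinol, C8 epimer of 27 | O=C1O[C@@H](C=C)[C@@H](C1)[C@@H](O)C[C@@]1(C)OC(C(=C)COCc2ccc(OC)cc2)=CC1=O
F4 | step 15 | (8R)-chloroacetate of 27 | O=C1O[C@@H](C=C)[C@@H](C1)[C@H](OC(=O)CCl)C[C@@]1(C)OC(C(=C)COCc2ccc(OC)cc2)=CC1=O
F5 | step 16 | bicyclic dithiane (ring closed, C8 still a 1,3-dithiane) | C1C(=O)O[C@H]2/C=C(/COCc4ccc(OC)cc4)C3=CC(=O)[C@@](C)(CC5(SCCCS5)[C@H]12)O3
F6 | step 16 | bicyclic C8 ketone | C1C(=O)O[C@H]2/C=C(/COCc4ccc(OC)cc4)C3=CC(=O)[C@@](C)(CC(=O)[C@H]12)O3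
F7 | step 17 | dilithio C8 alkoxide / lactone enolate of 27 | [Li]OC1=C[C@@H]([C@H](O[Li])C[C@@]2(C)OC(C(=C)COCc3ccc(OC)cc3)=CC2=O)[C@H](C=C)O1
F8 | step 17 | Mannich base of 27 (C11–CH2NMe2) | CN(C)CC1C(=O)O[C@@H](C=C)[C@@H]1[C@H](O)C[C@@]1(C)OC(C(=C)COCc2ccc(OC)cc2)=CC1=O
F9 | step 17 | trimethylammonium iodide of F8 | C[N+](C)(C)CC1C(=O)O[C@@H](C=C)[C@@H]1[C@H](O)C[C@@]1(C)OC(C(=C)COCc2ccc(OC)cc2)=CC1=O.[I-]
F10 | step 17 | α-methylene lactone of 27 (open tetraene) | C=C1C(=O)O[C@@H](C=C)[C@@H]1[C@H](O)C[C@@]1(C)OC(C(=C)COCc2ccc(OC)cc2)=CC1=O
F0 | step 11 | none | none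
A1 | alternative 1 | seco S-ethyl thioester / terminal alkyne | C=C1C(=O)O[C@@H](/C=C(/CO[Si](C)(C)C(C)(C)C)C#C)[C@@H]1[C@H](OC(=O)/C=C/C)C[C@@](C)(O[Si](CC)(CC)CC)C(=O)SCC
A2 | alternative 1 | ten-membered ynone | C=C1C(=O)O[C@H]2/C=C(/CO[Si](C)(C)C(C)(C)C)C#CC(=O)[C@@](C)(C[C@@H](OC(=O)/C=C/C)[C@H]12)O[Si](CC)(CC)CC
A3 | alternative 2 | seco (Z)-alkenyl iodide / C6 aldehyde | I/C=C(/CO[Si](C)(C)C(C)(C)C)C1=CC(=O)[C@@](C)(C[C@@H](O[Si](CC)(CC)CC)[C@@H](C=O)CC(=O)OC)O1
A4 | alternative 2 | macrocyclic C6 allylic alcohol | O[C@H]1/C=C(/CO[Si](C)(C)C(C)(C)C)C2=CC(=O)[C@@](C)(C[C@@H](O[Si](CC)(CC)CC)[C@@H]1CC(=O)OC)O2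
A5 | alternative 3 | cyclooct-2-enone carrying the C10 ynol ether | C=C1C(=O)O[C@H]2/C=C\C(=O)[C@](C)(OC#CCO[Si](C)(C)C(C)(C)C)C[C@@H](OC(=O)/C=C/C)[C@H]12
A6 | alternative 3 | alkoxycyclobutene photoadduct | C=C1C(=O)O[C@H]2C3C(CO[Si](C)(C)C(C)(C)C)=C4O[C@](C)(C[C@@H](OC(=O)/C=C/C)[C@H]12)C(=O)C34
A7 | alternative 3 | 15-O-TBS ether of the target | C=C1C(=O)O[C@H]2/C=C(/CO[Si](C)(C)C(C)(C)C)C3=CC(=O)[C@@](C)(C[C@@H](OC(=O)/C=C/C)[C@H]12)O3
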